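**Retrosynthetic overview**
- The retro-decaene is unveiled last: a C40 diol with tertiary carbinols at C9 and C9' loses two molecules of water (1,4- and vinylogous elimination), then the silyl ether is cleaved.
- The C40 skeleton comes from a C18 hexaenedione (from glyoxal, a C5 cyanophosphonate and an acetonyl ylide) that takes up two ring acetylides in sequence; LiAlH4 then turns both alkynes into E-alkenes.
- Rings: the didehydro ring is bought as safranal. The hydroxylated ring is the only ring made, by a formal [4+2] (double Michael addition–elimination) of a 1-methoxy-3-silyloxydiene with mesityl oxide that forms C1–C2 and C5–C6 in one flask.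
- Enabling feature: in the hydroxylated ring the exocyclic C6=C7 alkene marks C7 as a latent carbonyl, so the gem-dimethyl carbon C1 is its β-carbon (acceptor) and C6 its α-carbon (donor). Oxygenated C3 and methyl-bearing sp2 C5 are 1,3-related like a β-diketone enol ether, so C2 is a donor and C5 an acceptor: C2–C3–C4–C5 plus C6–C1.
- The C3 stereocentre is set by catalyst-controlled asymmetric transfer hydrogenation of the ring enone; the ring acetyl group becomes the C7≡C8 alkyne.

Key step: step 2

Remark on the chemistry: ring positions are given in carotenoid numbering (C1 = CMe2, C2 = CH2, C3 = CHOH, C4 = CH=, C5 = C(CH3)=, C6 = ring carbon carrying the exocyclic alkene, C7 = first chain carbon). All starting materials are taken as catalogue chemicals (glyoxal as its 40 wt % aqueous solution). Compounds 6–11, 21, 22, 24 and 25 are carried as mixtures of epimers at ring C6 and at the tertiary carbinol carbons, which all become sp2 in step 13. The target geometry is taken as drawn: all chain alkenes E, and at each ring the chain carbon C8 (C8') trans to the methyl-bearing ring carbon C5 (C5').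

Step 1
Reactants: 1 (3E)-4-methoxypent-3-en-2-one
Product: 2 (3E)-2-{[tert-butyl(dimethyl)silyl]oxy}-4-methoxypenta-1,3-diene
Conditions: TBSOTf, Et3N, Et2O, 0 °C
Reagents that add atoms: tert-butyldimethylsilyl trifluoromethanesulfonate, CC(C)(C)[Si](C)(C)OS(=O)(=O)C(F)(F)F
Why: Soft enolisation and O-silylation of the vinylogous ester at its acetyl methyl group (silyl enol ether formation) should give the 1-methoxy-3-silyloxydiene; the regioisomeric 2-methoxy-4-silyloxydiene, if formed, would converge on the same product in step 2.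

Step 2
Reactants: 2 (3E)-2-{[tert-butyl(dimethyl)silyl]oxy}-4-methoxypenta-1,3-diene; 3 mesityl oxide (4-methylpent-3-en-2-one)
Product: 5 4-acetyl-3,5,5-trimethylcyclohex-2-en-1-one (racemic), via cycloadduct 4 (not isolated)
Conditions: (CF3SO2)2NH (10 mol %), CH2Cl2, −78 → −20 °C; then 1 M HCl, THF, 0 °C → rt
Reagents that add atoms: none
Why: The acid should convert a little of 2 into t-BuMe2SiN(SO2CF3)2, which silylates the carbonyl of 3; the CH2 terminus of 2 then adds to the β,β-dimethyl carbon (Mukaiyama–Michael addition, C1–C2, quaternary centre) and the new silyl enol ether carbon C6 closes on the silyl-activated β-methoxy enone carbon C5 (second Michael addition, C5–C6) to give 4, from which aqueous acid removes the silyl group and methanol to leave the C4=C5 enone. The closest known reaction types are the superacid- or Lewis-acid-catalysed Diels–Alder and sequential Mukaiyama–Michael reactions of hindered 2-silyloxydienes with β,β-disubstituted enones, and the Lewis-acid-promoted cycloaddition of penta-1,3-diene to mesityl oxide, which forms the same two ring bonds. The single ring closes in a 6-(enolexo)-endo-trig mode, overall a formal [4+2] cycloaddition that need not be concerted, so the fully substituted diene terminus does not have to reach an s-cis geometry. The two new stereocentres form without control: the methoxy-bearing C5 of 4 is lost on elimination and C6 becomes sp2 in step 13, so no control is needed. The step needs regiocontrol and 1,4- over 1,2-addition; both are secured by the polarised diene (the CH2 terminus is the only strongly nucleophilic site, the methoxy-bearing terminus becomes electrophilic only after the first bond) and by the hindered ketone carbonyl of 3, whose only accessible electrophilic site is the β-carbon. The methoxy leaving group fixes the alkene at C4=C5 and the acetyl group is the handle for C7.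

Step 3
Reactants: 5 4-acetyl-3,5,5-trimethylcyclohex-2-en-1-one (racemic)
Product: 6 1-[(4S)-4-hydroxy-2,6,6-trimethylcyclohex-2-en-1-yl]ethan-1-one (both C1 epimers)
Conditions: RuCl[(S,S)-TsDPEN](p-cymene) (1 mol %), HCO2H/Et3N (5:2), EtOAc, 25 °C
Reagents that add atoms: none
Why: Noyori–Ikariya asymmetric transfer hydrogenation should deliver hydride to the unhindered conjugated ring carbonyl under catalyst control, with the alkenyl arm in the position the aryl group takes in aryl ketones, setting the (S)-carbinol in a CH=C(CH3)/CH2–CMe2 environment for which this catalyst class is established; the hindered dialkyl acetyl ketone is a poor substrate and should stay.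

Step 4
Reactants: 6 1-[(4S)-4-hydroxy-2,6,6-trimethylcyclohex-2-en-1-yl]ethan-1-one
Product: 7 1-[(4S)-4-{[tert-butyl(dimethyl)silyl]oxy}-2,6,6-trimethylcyclohex-2-en-1-yl]ethan-1-one (both C1 epimers)
Conditions: TBSCl, imidazole, DMF, rt
Reagents that add atoms: tert-butyldimethylsilyl chloride, CC(C)(C)[Si](C)(C)Cl
Why: Standard silylation of the secondary allylic alcohol protects the C3 oxygen through the organometallic, hydride and mild-acid steps without touching the stereocentre.

Step 5
Reactants: 7 1-[(4S)-4-{[tert-butyl(dimethyl)silyl]oxy}-2,6,6-trimethylcyclohex-2-en-1-yl]ethan-1-one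
Product: 11 tert-butyl{[(1S)-4-ethynyl-3,5,5-trimethylcyclohex-2-en-1-yl]oxy}dimethylsilane (both C4 epimers), via lithium enolate 8 (not isolated), via enol phosphate 9 (not isolated), via lithium acetylide 10 (not isolated)
Conditions: LiN(i-Pr)2 (1.1 equiv), THF, −78 °C; ClP(O)(OEt)2, −78 °C → rt; LiN(i-Pr)2 (2.3 equiv), −78 → 0 °C; H2O
Reagents that add atoms: diethyl chlorophosphate, CCOP(Cl)(=O)OCC (its atoms stay only in 9); LiN(i-Pr)2, [Li]N(C(C)C)C(C)C (its lithium stays only in 8 and 10)
Why: Kinetic deprotonation at the methyl group (the hindered ring methine is not touched), O-phosphorylation and base-induced β-elimination of diethyl phosphate is the established one-pot conversion of methyl ketones into terminal alkynes; the acetylide formed with the excess base is protonated on work-up so that 11 can be purified.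

Step 6
Reactants: 12 safranal (2,6,6-trimethylcyclohexa-1,3-diene-1-carbaldehyde)
Product: 13 1-ethynyl-2,6,6-trimethylcyclohexa-1,3-diene
Conditions: Me3SiCHN2, LiN(i-Pr)2, THF, −78 °C; then 12, −78 °C → rt; H2O
Reagents that add atoms: trimethylsilyldiazomethane, C[Si](C)(C)C=[N+]=[N-] (supplies the terminal alkyne carbon)
Why: Colvin rearrangement: the lithiated diazomethane adds to the aldehyde, Peterson-type loss of silanolate gives a diazoalkene, and loss of N2 with 1,2-hydrogen shift of the alkylidene carbene should give the dienyne.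

Step 7
Reactants: 14 glyoxal (40 wt % in water); 15 diethyl [(2E)-3-cyano-2-methylprop-2-en-1-yl]phosphonate (2.1 equiv)
Product: 16 (2E,4E,6E,8E)-3,8-dimethyldeca-2,4,6,8-tetraenedinitrile
Conditions: NaOEt, EtOH, 0 °C; then 14 added slowly, 0 °C → rt; crystallisation
Reagents that add atoms: none
Why: Two-fold Horner–Wadsworth–Emmons olefination of the dialdehyde with the allylic phosphonate anion should give E-configured new alkenes; any 2Z isomers at the nitrile-bearing alkenes are removed by crystallisation of the all-E dinitrile.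

Step 8
Reactants: 16 (2E,4E,6E,8E)-3,8-dimethyldeca-2,4,6,8-tetraenedinitrile
Product: 18 (2E,4E,6E,8E)-3,8-dimethyldeca-2,4,6,8-tetraenedial, via bis(aluminoimine) 17 (not isolated)
Conditions: i-Bu2AlH (2.4 equiv), CH2Cl2, −78 °C; then wet SiO2, H2O, 0 °C
Reagents that add atoms: water, O (the two aldehyde oxygens); i-Bu2AlH, CC(C)C[AlH]CC(C)C (its aluminium and isobutyl groups stay only in 17)
Why: Partial reduction of conjugated nitriles stops at the N-aluminoaldimine, which is hydrolysed on work-up to the enal, the standard nitrile-to-aldehyde reduction of polyene chemistry.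

Step 9
Reactants: 18 (2E,4E,6E,8E)-3,8-dimethyldeca-2,4,6,8-tetraenedial; 19 1-(triphenylphosphoranylidene)propan-2-one (2.3 equiv)
Product: 20 (3E,5E,7E,9E,11E,13E)-6,11-dimethylhexadeca-3,5,7,9,11,13-hexaene-2,15-dione
Conditions: toluene, 90 °C
Reagents that add atoms: none
Why: Two-fold Wittig olefination with the stabilised ylide should be E-selective and gives the symmetrical diketone whose carbonyl carbons are C9 and C9' and whose methyl groups are the future C9 and C9' methyls.

Step 10
Reactants: 11 tert-butyl{[(1S)-4-ethynyl-3,5,5-trimethylcyclohex-2-en-1-yl]oxy}dimethylsilane; 20 (3E,5E,7E,9E,11E,13E)-6,11-dimethylhexadeca-3,5,7,9,11,13-hexaene-2,15-dione (3 equiv)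
Product: 22 (3E,5E,7E,9E,11E,13E)-17-[(4S)-4-{[tert-butyl(dimethyl)silyl]oxy}-2,6,6-trimethylcyclohex-2-en-1-yl]-15-hydroxy-6,11,15-trimethylheptadeca-3,5,7,9,11,13-hexaen-16-yn-2-one, via bromomagnesium acetylide 21 (not isolated)
Conditions: 11, EtMgBr (1.05 equiv), THF, 0 → 40 °C; added to 20, THF, −20 → 0 °C; H2O; excess 20 recovered
Reagents that add atoms: ethylmagnesium bromide, CC[Mg]Br (its magnesium and bromine stay only in 21)
Why: Deprotonation of the terminal alkyne by the ethyl Grignard reagent gives the alkynylmagnesium bromide, whose 1,2-addition to a methyl ketone (Grignard ethynylation as in classical polyene chemistry) forms the C8–C9 bond; the weakly basic magnesium acetylide should add rather than enolise, the excess of recoverable 20 limits double addition, and the new carbinol centre is uncontrolled because it is destroyed in step 13.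

Step 11
Reactants: 22 the mono-adduct of step 10; 13 1-ethynyl-2,6,6-trimethylcyclohexa-1,3-diene (2.4 equiv)
Product: 24 (4E,6E,8E,10E,12E,14E)-1-[(4S)-4-{[tert-butyl(dimethyl)silyl]oxy}-2,6,6-trimethylcyclohex-2-en-1-yl]-3,7,12,16-tetramethyl-18-(2,6,6-trimethylcyclohexa-1,3-dien-1-yl)octadeca-4,6,8,10,12,14-hexaene-1,17-diyne-3,16-diol, via lithium acetylide 23 (not isolated)
Conditions: 13, n-BuLi (2.3 equiv), THF, −78 °C; then 22, −78 → 0 °C; H2O
Reagents that add atoms: n-butyllithium, [Li]CCCC (its lithium stays only in 23)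
Why: The first equivalent of acetylide deprotonates the tertiary alcohol and the second adds 1,2 to the remaining methyl ketone (acetylide addition to a ketone), completing the C40 skeleton; the second carbinol centre is again uncontrolled and later destroyed.

Step 12
Reactants: 24 the C40 diynediol of step 11
Product: 25 (1E,4E,6E,8E,10E,12E,14E,17E)-1-[(4S)-4-{[tert-butyl(dimethyl)silyl]oxy}-2,6,6-trimethylcyclohex-2-en-1-yl]-3,7,12,16-tetramethyl-18-(2,6,6-trimethylcyclohexa-1,3-dien-1-yl)octadeca-1,4,6,8,10,12,14,17-octaene-3,16-diol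
Conditions: LiAlH4 (4 equiv), THF, 0 → 45 °C; H2O work-up
Reagents that add atoms: none
Why: Alkoxide-directed trans-hydroalumination of propargylic alcohols should reduce both alkynes to E-alkenes, the classical way to E-allylic carbinols in polyene synthesis, leaving the polyene and the silyl ether untouched.

Step 13
Reactants: 25 the C40 octaenediol of step 12
Product: 26 the tert-butyldimethylsilyl ether of the target (3S, alkene geometry of the target)
Conditions: pyridinium p-toluenesulfonate (10 mol %), toluene, 40 °C, argon, dark; then I2 (1 mol %), rt, diffuse light; chromatography and crystallisation of the isomer with the target geometry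
Reagents that add atoms: none
Why: Acid-catalysed E1 dehydration of the anhydroretinol type: each tertiary doubly allylic alcohol ionises to a polyenyl cation that loses a ring proton (C6–H in the silyloxy ring, a C2'–H at the vinylogous position in the safranal-derived ring) to give the fully conjugated retro-polyene as the thermodynamic product. The ring C6 and both carbinol stereocentres vanish, and alkene geometry is set by equilibration (the chain carbon at each exocyclic alkene should prefer the side of the gem-dimethyl carbon, away from the in-plane ring methyl), with other isomers recycled through the iodine step.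

Step 14
Reactants: 26 the tert-butyldimethylsilyl ether of the target
Product: 27 target CNP0202479.1, the (3S)-3-hydroxy retro-carotenoid with one 2,3-didehydro retro end group
Conditions: Bu4NF, THF, 0 °C → rt; exclusion of light and acid
Reagents that add atoms: none
Why: Fluoride-induced desilylation cleaves the Si–O bond only, so the (S)-carbinol set in step 3 is not touched.

**Compound list**
1 | (3E)-4-methoxypent-3-en-2-one | CC(=O)/C=C(\C)OC | starting material
2 | (3E)-2-{[tert-butyl(dimethyl)silyl]oxy}-4-methoxypenta-1,3-diene | C=C(O[Si](C)(C)C(C)(C)C)/C=C(\C)OC | intermediate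
3 | mesityl oxide (4-methylpent-3-en-2-one) | CC(=O)C=C(C)C | starting material
4 | 1-[4-{[tert-butyl(dimethyl)silyl]oxy}-2-methoxy-2,6,6-trimethylcyclohex-3-en-1-yl]ethan-1-one (racemic, diastereomer mixture) | CC(=O)C1C(C)(OC)C=C(O[Si](C)(C)C(C)(C)C)CC1(C)C | intermediate (not isolated)
5 | 4-acetyl-3,5,5-trimethylcyclohex-2-en-1-one (racemic) | CC(=O)C1C(C)=CC(=O)CC1(C)C | intermediate
6 | 1-[(4S)-4-hydroxy-2,6,6-trimethylcyclohex-2-en-1-yl]ethan-1-one (both C1 epimers) | CC(=O)C1C(C)=C[C@@H](O)CC1(C)C | intermediate
7 | 1-[(4S)-4-{[tert-butyl(dimethyl)silyl]oxy}-2,6,6-trimethylcyclohex-2-en-1-yl]ethan-1-one (both C1 epimers) | CC(=O)C1C(C)=C[C@@H](O[Si](C)(C)C(C)(C)C)CC1(C)C | intermediate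
8 | lithium enolate of 7 (methyl side) | [Li]OC(=C)C1C(C)=C[C@@H](O[Si](C)(C)C(C)(C)C)CC1(C)C | intermediate (not isolated)
9 | diethyl 1-[(4S)-4-{[tert-butyl(dimethyl)silyl]oxy}-2,6,6-trimethylcyclohex-2-en-1-yl]ethenyl phosphate | C=C(OP(=O)(OCC)OCC)C1C(C)=C[C@@H](O[Si](C)(C)C(C)(C)C)CC1(C)C | intermediate (not isolated)
10 | lithium acetylide of 11 | [Li]C#CC1C(C)=C[C@@H](O[Si](C)(C)C(C)(C)C)CC1(C)C | intermediate (not isolated)
11 | tert-butyl{[(1S)-4-ethynyl-3,5,5-trimethylcyclohex-2-en-1-yl]oxy}dimethylsilane (both C4 epimers) | C#CC1C(C)=C[C@@H](O[Si](C)(C)C(C)(C)C)CC1(C)C | intermediate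
12 | safranal (2,6,6-trimethylcyclohexa-1,3-diene-1-carbaldehyde) | CC1=C(C=O)C(C)(C)CC=C1 | starting material
13 | 1-ethynyl-2,6,6-trimethylcyclohexa-1,3-diene | CC1=C(C#C)C(C)(C)CC=C1 | intermediate
14 | glyoxal (ethanedial) | O=CC=O | starting material
15 | diethyl [(2E)-3-cyano-2-methylprop-2-en-1-yl]phosphonate | CCOP(=O)(OCC)C/C(C)=C/C#N | starting material
16 | (2E,4E,6E,8E)-3,8-dimethyldeca-2,4,6,8-tetraenedinitrile | N#C/C=C(C)/C=C/C=C/C(C)=C/C#N | intermediate
17 | N,N'-bis(diisobutylalumino) diimine of 18 | CC(C)C[Al](CC(C)C)N=C/C=C(C)/C=C/C=C/C(C)=C/C=N[Al](CC(C)C)CC(C)C | intermediate (not isolated)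
18 | (2E,4E,6E,8E)-3,8-dimethyldeca-2,4,6,8-tetraenedial | O=C/C=C(C)/C=C/C=C/C(C)=C/C=O | intermediate
19 | 1-(triphenylphosphoranylidene)propan-2-one | CC(=O)C=P(c1ccccc1)(c1ccccc1)c1ccccc1 | starting material
20 | (3E,5E,7E,9E,11E,13E)-6,11-dimethylhexadeca-3,5,7,9,11,13-hexaene-2,15-dione | CC(=O)/C=C/C=C(C)/C=C/C=C/C(C)=C/C=C/C(C)=O | intermediate
21 | bromomagnesium acetylide of 11, {[(4S)-4-{[tert-butyl(dimethyl)silyl]oxy}-2,6,6-trimethylcyclohex-2-en-1-yl]ethynyl}magnesium bromide | Br[Mg]C#CC1C(C)=C[C@@H](O[Si](C)(C)C(C)(C)C)CC1(C)C | intermediate (not isolated)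
22 | (3E,5E,7E,9E,11E,13E)-17-[(4S)-4-{[tert-butyl(dimethyl)silyl]oxy}-2,6,6-trimethylcyclohex-2-en-1-yl]-15-hydroxy-6,11,15-trimethylheptadeca-3,5,7,9,11,13-hexaen-16-yn-2-one (diastereomer mixture) | CC(=O)/C=C/C=C(C)/C=C/C=C/C(C)=C/C=C/C(C)(O)C#CC1C(C)=C[C@@H](O[Si](C)(C)C(C)(C)C)CC1(C)C | intermediate
23 | lithium acetylide of 13 | [Li]C#CC1=C(C)C=CCC1(C)C | intermediate (not isolated)
24 | (4E,6E,8E,10E,12E,14E)-1-[(4S)-4-{[tert-butyl(dimethyl)silyl]oxy}-2,6,6-trimethylcyclohex-2-en-1-yl]-3,7,12,16-tetramethyl-18-(2,6,6-trimethylcyclohexa-1,3-dien-1-yl)octadeca-4,6,8,10,12,14-hexaene-1,17-diyne-3,16-diol (diastereomer mixture) | CC1=C(C#CC(C)(O)/C=C/C=C(C)/C=C/C=C/C(C)=C/C=C/C(C)(O)C#CC2C(C)=C[C@@H](O[Si](C)(C)C(C)(C)C)CC2(C)C)C(C)(C)CC=C1 | intermediate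
25 | (1E,4E,6E,8E,10E,12E,14E,17E)-1-[(4S)-4-{[tert-butyl(dimethyl)silyl]oxy}-2,6,6-trimethylcyclohex-2-en-1-yl]-3,7,12,16-tetramethyl-18-(2,6,6-trimethylcyclohexa-1,3-dien-1-yl)octadeca-1,4,6,8,10,12,14,17-octaene-3,16-diol (diastereomer mixture) | CC1=C(/C=C/C(C)(O)/C=C/C=C(C)/C=C/C=C/C(C)=C/C=C/C(C)(O)/C=C/C2C(C)=C[C@@H](O[Si](C)(C)C(C)(C)C)CC2(C)C)C(C)(C)CC=C1 | intermediate
26 | tert-butyldimethylsilyl ether of the target (3S, alkene geometry of the target) | CC1=CC=CC(C)(C)\C1=C/C=C(C)/C=C/C=C(C)/C=C/C=C/C(C)=C/C=C/C(C)=C/C=C1/C(C)=C[C@@H](O[Si](C)(C)C(C)(C)C)CC1(C)C | intermediate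
27 | CNP0202479.1, (3S)-3-hydroxy retro-carotenoid with one 2,3-didehydro retro end group | CC1=CC=CC(C)(C)\C1=C/C=C(C)/C=C/C=C(C)/C=C/C=C/C(C)=C/C=C/C(C)=C/C=C1/C(C)=C[C@@H](O)CC1(C)C | target

**Totals**
Total step count: 14.
Longest linear sequence: 10 steps (steps 1–5, then 10–14).

**Steps most likely to fail**

Step 2 (key step). The silyl enol ether terminus of 2 may be lost to protodesilylation before it adds to the hindered enone, or the sequence may stop after the first conjugate addition because closure at the fully substituted, methoxy-bearing terminus is too slow. The fallback sets out from 3 and comes back at 5. (E)-Pent-3-en-2-one is silylated (TBSOTf, Et3N) to (3E)-2-{[tert-butyl(dimethyl)silyl]oxy}penta-1,3-diene F1, whose unhindered E-methyl terminus allows a concerted Diels–Alder reaction with 3 under AlBr3/AlMe3 (toluene–CH2Cl2, −5 °C). This forms the same two ring bonds and gives the silyl enol ether 1-[4-{[tert-butyl(dimethyl)silyl]oxy}-2,6,6-trimethylcyclohex-3-en-1-yl]ethan-1-one F2. Saegusa–Ito dehydrogenation (Pd(OAc)2, MeCN, rt) then places the alkene at C4=C5 regiospecifically and gives 5.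

Step 13. The acid may also ionise the allylic silyl ether once the polyene is in place (loss of the oxygen function), and proton loss may give cross-conjugated or geometric isomers that do not converge. The fallback sets out from 25 and comes back at 27; it removes the ionisable C3–O bond before the elimination. Bu4NF cleaves the silyl ether to the desilylated triol of 25 F3, MnO2 (CH2Cl2) oxidises only the secondary allylic alcohol to the keto-diol F4, and the same acid treatment then gives the acid-stable 3-oxo retro-polyene F5. Corey–Bakshi–Shibata reduction of its single ketone ((R)-2-methyl-CBS-oxazaborolidine, catecholborane, toluene, −78 °C, polyenyl arm as the large group) would re-set the (S)-carbinol and give 27.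

Step 3. Hydride transfer may also reduce the acetyl ketone or the enone alkene, or facial selectivity may be poor with the racemic ring centre next door. The fallback sets out from 4 (isolated after an Et3N quench instead of the acid treatment) and comes back at 11. The acetyl group of 4 is converted as in step 5 through the enol phosphate diethyl 1-[4-{[tert-butyl(dimethyl)silyl]oxy}-2-methoxy-2,6,6-trimethylcyclohex-3-en-1-yl]ethenyl phosphate F6 into the alkyne tert-butyl[(4-ethynyl-3-methoxy-3,5,5-trimethylcyclohex-1-en-1-yl)oxy]dimethylsilane F7. 1 M HCl in THF unmasks 4-ethynyl-3,5,5-trimethylcyclohex-2-en-1-one F8, which has only one carbonyl. Corey–Bakshi–Shibata reduction ((R)-2-methyl-CBS-oxazaborolidine, catecholborane) then gives (1S)-4-ethynyl-3,5,5-trimethylcyclohex-2-en-1-ol F9, and silylation (TBSCl, imidazole) gives 11.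

**Further compounds**
F1 | step 2 | (3E)-2-{[tert-butyl(dimethyl)silyl]oxy}penta-1,3-diene | C=C(O[Si](C)(C)C(C)(C)C)/C=C/C
F2 | step 2 | 1-[4-{[tert-butyl(dimethyl)silyl]oxy}-2,6,6-trimethylcyclohex-3-en-1-yl]ethan-1-one (racemic, diastereomer mixture) | CC(=O)C1C(C)C=C(O[Si](C)(C)C(C)(C)C)CC1(C)C
F3 | step 13 | desilylated triol of 25 | CC1=C(/C=C/C(C)(O)/C=C/C=C(C)/C=C/C=C/C(C)=C/C=C/C(C)(O)/C=C/C2C(C)=C[C@@H](O)CC2(C)C)C(C)(C)CC=C1
F4 | step 13 | keto-diol (ring enone, two tertiary carbinols) | CC1=C(/C=C/C(C)(O)/C=C/C=C(C)/C=C/C=C/C(C)=C/C=C/C(C)(O)/C=C/C2C(C)=CC(=O)CC2(C)C)C(C)(C)CC=C1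
F5 | step 13 | 3-oxo retro-polyene (ketone of the target) | CC1=CC=CC(C)(C)\C1=C/C=C(C)/C=C/C=C(C)/C=C/C=C/C(C)=C/C=C/C(C)=C/C=C1/C(C)=CC(=O)CC1(C)C
F6 | step 3 | diethyl 1-[4-{[tert-butyl(dimethyl)silyl]oxy}-2-methoxy-2,6,6-trimethylcyclohex-3-en-1-yl]ethenyl phosphate | C=C(OP(=O)(OCC)OCC)C1C(C)(OC)C=C(O[Si](C)(C)C(C)(C)C)CC1(C)C
F7 | step 3 | tert-butyl[(4-ethynyl-3-methoxy-3,5,5-trimethylcyclohex-1-en-1-yl)oxy]dimethylsilane | C#CC1C(C)(OC)C=C(O[Si](C)(C)C(C)(C)C)CC1(C)C
F8 | step 3 | 4-ethynyl-3,5,5-trimethylcyclohex-2-en-1-one (racemic) | C#CC1C(C)=CC(=O)CC1(C)C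
F9 | step 3 | (1S)-4-ethynyl-3,5,5-trimethylcyclohex-2-en-1-ol (both C4 epimers) | C#CC1C(C)=C[C@@H](O)CC1(C)C
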